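**Retrosynthetic overview**

1. Feature: the benzene ring C4a–C5–C6–C7–C8–C8a of the isochromanone carries oxygen at C6 and C8, the C1 acyl carbon on C8a and the C4 methylene on C4a. This is the pattern of a folded β-polyketone, so the ring is built from an open chain by joining C4a to C8a in an aldol condensation.
2. Lactone ring (O2–C1, closed last): the C3 oxygen, freed from its silyl ether, opens a 2,2-dimethylbenzodioxinone that holds C1 and the C8 oxygen, with loss of acetone.
3. Benzene ring (C4a–C8a, closed second): amine-mediated cycloaromatization of a 2,4-dioxoalkyl chain on dioxinone C6; the dioxinone ring itself is bought.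
4. Diketo-dioxinone (C4a–C5 bond): keto-dioxinone dianion plus a (3R)-3-silyloxy Weinreb amide; C3 comes from Noyori hydrogenation of a β-keto ester made by Roskamp homologation of (S)-11-methoxydodecanal.
5. C10' stereocentre: (S)-propylene oxide opened by the Grignard reagent of 10-bromodec-1-ene, then O-methylation and ozonolysis.

Key step: step 10

Remark: the target is read as (3R)-6,8-dihydroxy-3-[(10S)-10-methoxyundecyl]isochroman-1-one. Enolizable compounds are drawn as keto tautomers, and primed locants C1'–C6' count the side chain of 16 outward from dioxinone C6.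

**Route**

Step 1
Reactants: 1 10-bromodec-1-ene; 2 (S)-propylene oxide
Product: 4 (2S)-tridec-12-en-2-ol, via dec-9-enylmagnesium bromide 3 (not isolated)
Conditions: Mg, THF, rt → 40 °C; then CuI (10 mol %), 2, −30 → 0 °C; aq NH4Cl
Reagents that add atoms: none
Why: Copper-catalysed Grignard opening of a terminal epoxide proceeds by SN2 attack at the unsubstituted CH2, so the oxygen-bearing stereocentre of 2 is carried over unchanged as the (S)-carbinol (future C10').

Step 2
Reactants: 4 (2S)-tridec-12-en-2-ol
Product: 5 (12S)-12-methoxytridec-1-ene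
Conditions: NaH, MeI, THF, 0 °C → rt
Reagents that add atoms: iodomethane, CI
Why: Williamson ether synthesis on the sodium alkoxide; the C–O bond of the stereocentre stays intact, so the configuration is kept.

Step 3
Reactants: 5 (12S)-12-methoxytridec-1-ene
Product: 7 (11S)-11-methoxydodecanal, via secondary ozonide 6 (not isolated)
Conditions: O3, CH2Cl2, −78 °C; then PPh3, −78 °C → rt
Reagents that add atoms: ozone, [O-][O+]=O
Why: Ozonolysis of the terminal alkene (cycloaddition, cycloreversion and recombination to the 1,2,4-trioxolane) followed by reductive cleavage with PPh3 should give the aldehyde without over-oxidation, the saturated methyl ether being inert at −78 °C.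

Step 4
Reactants: 7 (11S)-11-methoxydodecanal
Product: 8 ethyl (13S)-13-methoxy-3-oxotetradecanoate
Conditions: ethyl diazoacetate, SnCl2 (10 mol %), CH2Cl2, rt
Reagents that add atoms: ethyl diazoacetate, CCOC(=O)C=[N+]=[N-]
Why: Roskamp homologation, in which SnCl2 activates the aldehyde for addition of the diazo carbon and a 1,2-hydride shift with loss of N2 gives the β-keto ester directly.

Step 5
Reactants: 8 ethyl (13S)-13-methoxy-3-oxotetradecanoate
Product: 9 ethyl (3R,13S)-3-hydroxy-13-methoxytetradecanoate
Conditions: H2 (4 atm), RuCl2[(R)-BINAP] (0.5 mol %), EtOH, 80 °C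
Reagents that add atoms: none
Why: Noyori asymmetric hydrogenation of a β-keto ester through the chelated ruthenium keto-ester complex; the (R)-BINAP ligand sets the new C3 centre as (R), the sense it shows for unbranched 3-oxoalkanoates, and the remote C13 centre has no influence.

Step 6
Reactants: 9 ethyl (3R,13S)-3-hydroxy-13-methoxytetradecanoate
Product: 10 (3R,13S)-3-hydroxy-N,13-dimethoxy-N-methyltetradecanamide
Conditions: MeNHOMe·HCl (2.5 equiv), iPrMgCl (6 equiv), THF, −20 → 0 °C; aq NH4Cl
Reagents that add atoms: N,O-dimethylhydroxylamine hydrochloride, CNOC.Cl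
Why: Weinreb amide formation by aminolysis of the ester with the chloromagnesium amide; the magnesium β-alkoxide formed first protects the substrate against elimination and retro-aldol cleavage at low temperature.

Step 7
Reactants: 10 (3R,13S)-3-hydroxy-N,13-dimethoxy-N-methyltetradecanamide
Product: 11 (3R,13S)-3-(tert-butyldimethylsilyloxy)-N,13-dimethoxy-N-methyltetradecanamide
Conditions: TBSCl, imidazole, DMF, rt
Reagents that add atoms: tert-butyldimethylsilyl chloride, CC(C)(C)[Si](C)(C)Cl
Why: Standard imidazole-mediated silylation of a secondary alcohol; the silyl ether keeps the C3 oxygen from adding to the ketones introduced later.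

Step 8
Reactants: 12 2,2,6-trimethyl-4H-1,3-dioxin-4-one
Product: 14 2,2-dimethyl-6-(2-oxopropyl)-4H-1,3-dioxin-4-one, via lithium dienolate 13 (not isolated)
Conditions: 12 (2 equiv), LiN(SiMe3)2 (2 equiv), THF, −78 °C; AcCl (1 equiv), −78 → −40 °C; aq NH4Cl
Reagents that add atoms: acetyl chloride, CC(=O)Cl
Why: Vinylogous Claisen-type C-acylation, in which the lithium dienolate formed at the 6-methyl group reacts with acetyl chloride at its γ-carbon; two equivalents of dienolate are used because the more acidic product consumes one.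

Step 9
Reactants: 14 2,2-dimethyl-6-(2-oxopropyl)-4H-1,3-dioxin-4-one; 11 (3R,13S)-3-(tert-butyldimethylsilyloxy)-N,13-dimethoxy-N-methyltetradecanamide
Product: 16 6-[(6R,16S)-6-(tert-butyldimethylsilyloxy)-16-methoxy-2,4-dioxoheptadecyl]-2,2-dimethyl-4H-1,3-dioxin-4-one, via dilithium dianion 15 (not isolated)
Conditions: 14 (1.5 equiv), LiN(iPr)2 (3.1 equiv), THF, −78 °C; then 11 (1.0 equiv), −78 → −30 °C; aq NH4Cl
Reagents that add atoms: none
Why: Claisen-type acylation of a 1,3-dicarbonyl dianion, whose second deprotonation occurs at the terminal methyl group; this most reactive carbanion adds to the Weinreb amide and the chelated tetrahedral intermediate survives until the quench, so no second addition should occur.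

Step 10
Reactants: 16 6-[(6R,16S)-6-(tert-butyldimethylsilyloxy)-16-methoxy-2,4-dioxoheptadecyl]-2,2-dimethyl-4H-1,3-dioxin-4-one
Product: 18 5-[(2R,12S)-2-(tert-butyldimethylsilyloxy)-12-methoxytridecyl]-7-hydroxy-2,2-dimethyl-4H-benzo[d][1,3]dioxin-4-one, via cyclic aldol adduct 17 (not isolated)
Conditions: Et3N (5 equiv), CH2Cl2, 0 °C → rt
Reagents that add atoms: none
Why: Et3N removes a proton from the doubly activated C1' methylene to give the extended dioxinone dienolate, whose α-carbon (dioxinone C5, future C8a) adds to the C4' ketone (future C4a); the tertiary aldol 17 then loses water and the C2' ketone enolizes, so the benzene ring forms irreversibly. The closest known reaction type is the base-mediated biomimetic cycloaromatization of diketo-dioxinones and 3,5,7-triketo esters to resorcylates, an intramolecular aldol condensation. The carbocycle closes in a 6-(enolexo)-exo-trig mode, with the enolate C=C outside the new ring and the C4' carbonyl oxygen exocyclic. No stereocentre is created: the carbinol centre of 17 disappears on dehydration, and the C6' silyloxy centre (future C3) and the methoxy centre are not acidic positions. The step needs C-aldol folding to beat Claisen-type and O-cyclization modes; the C4' ketone is far more electrophilic than the vinylogous-carbonate carbonyl of the dioxinone, room temperature is well below the point where the dioxinone fragments to an acyl ketene, and the silyl ether stops the C3 oxygen from closing a pyranone. The weak amine base should also keep E1cB loss of the β-silyloxy group slower than ring closure.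

Step 11
Reactants: 18 5-[(2R,12S)-2-(tert-butyldimethylsilyloxy)-12-methoxytridecyl]-7-hydroxy-2,2-dimethyl-4H-benzo[d][1,3]dioxin-4-one
Product: 20 (3R)-6,8-dihydroxy-3-[(10S)-10-methoxyundecyl]isochroman-1-one, via free alcohol 19 (not isolated)
Conditions: Bu4NF (3 equiv), THF, 0 °C → 40 °C; aq NH4Cl
Reagents that add atoms: none
Why: Fluoride desilylation gives the C3 alkoxide, which attacks the neighbouring dioxinone carbonyl in a six-membered intramolecular transesterification and expels the C8 oxygen as an acetone hemiketal that loses acetone; only the acyl C–O bond is made, so C3 keeps its configuration.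

**Compound list**

1 | 10-bromodec-1-ene | C=CCCCCCCCCBr | starting material
2 | (S)-propylene oxide | C[C@H]1CO1 | starting material
3 | dec-9-enylmagnesium bromide | C=CCCCCCCCC[Mg]Br | intermediate
4 | (2S)-tridec-12-en-2-ol | C[C@H](O)CCCCCCCCCC=C | intermediate
5 | (12S)-12-methoxytridec-1-ene | CO[C@@H](C)CCCCCCCCCC=C | intermediate
6 | 3-[(10S)-10-methoxyundecyl]-1,2,4-trioxolane (secondary ozonide, both epimers at the ring carbon) | CO[C@@H](C)CCCCCCCCCC1OCOO1 | intermediate
7 | (11S)-11-methoxydodecanal | CO[C@@H](C)CCCCCCCCCC=O | intermediate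
8 | ethyl (13S)-13-methoxy-3-oxotetradecanoate | CO[C@@H](C)CCCCCCCCCC(=O)CC(=O)OCC | intermediate
9 | ethyl (3R,13S)-3-hydroxy-13-methoxytetradecanoate | CO[C@@H](C)CCCCCCCCC[C@@H](O)CC(=O)OCC | intermediate
10 | (3R,13S)-3-hydroxy-N,13-dimethoxy-N-methyltetradecanamide | CO[C@@H](C)CCCCCCCCC[C@@H](O)CC(=O)N(C)OC | intermediate
11 | (3R,13S)-3-(tert-butyldimethylsilyloxy)-N,13-dimethoxy-N-methyltetradecanamide | CO[C@@H](C)CCCCCCCCC[C@@H](O[Si](C)(C)C(C)(C)C)CC(=O)N(C)OC | intermediate
12 | 2,2,6-trimethyl-4H-1,3-dioxin-4-one | CC1=CC(=O)OC(C)(C)O1 | starting material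
13 | lithium 2,2-dimethyl-6-methylidene-6H-1,3-dioxin-4-olate (lithium dienolate of 12) | C=C1C=C(O[Li])OC(C)(C)O1 | intermediate
14 | 2,2-dimethyl-6-(2-oxopropyl)-4H-1,3-dioxin-4-one | CC(=O)CC1=CC(=O)OC(C)(C)O1 | intermediate
15 | dilithium dianion of 14 (dilithium 2,2-dimethyl-6-(2-oxidoprop-2-enylidene)-6H-1,3-dioxin-4-olate) | C=C(O[Li])C=C1C=C(O[Li])OC(C)(C)O1 | intermediate
16 | 6-[(6R,16S)-6-(tert-butyldimethylsilyloxy)-16-methoxy-2,4-dioxoheptadecyl]-2,2-dimethyl-4H-1,3-dioxin-4-one | CO[C@@H](C)CCCCCCCCC[C@@H](O[Si](C)(C)C(C)(C)C)CC(=O)CC(=O)CC1=CC(=O)OC(C)(C)O1 | intermediate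
17 | 5-[(2R,12S)-2-(tert-butyldimethylsilyloxy)-12-methoxytridecyl]-5-hydroxy-2,2-dimethyl-5,6-dihydro-4H-benzo[d][1,3]dioxine-4,7(8H)-dione (both epimers at C5) | CO[C@@H](C)CCCCCCCCC[C@@H](O[Si](C)(C)C(C)(C)C)CC1(O)CC(=O)CC2=C1C(=O)OC(C)(C)O2 | intermediate
18 | 5-[(2R,12S)-2-(tert-butyldimethylsilyloxy)-12-methoxytridecyl]-7-hydroxy-2,2-dimethyl-4H-benzo[d][1,3]dioxin-4-one | CO[C@@H](C)CCCCCCCCC[C@@H](O[Si](C)(C)C(C)(C)C)Cc1cc(O)cc2OC(C)(C)OC(=O)c12 | intermediate
19 | 7-hydroxy-5-[(2R,12S)-2-hydroxy-12-methoxytridecyl]-2,2-dimethyl-4H-benzo[d][1,3]dioxin-4-one | CO[C@@H](C)CCCCCCCCC[C@@H](O)Cc1cc(O)cc2OC(C)(C)OC(=O)c12 | intermediate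
20 | (3R)-6,8-dihydroxy-3-[(10S)-10-methoxyundecyl]isochroman-1-one | CO[C@@H](C)CCCCCCCCC[C@@H]1Cc2cc(O)cc(O)c2C(=O)O1 | target

**Step count**

Total: 11 steps. Longest linear sequence: 10 steps (steps 1–7, 9, 10, 11); step 8 is a one-step side branch.

**Steps most likely to fail**

Step 10 (key step). The ring closure may stop at the hydrated aldol stage, or the base may divert the substrate into O-cyclization or into E1cB loss of the silyloxy group before the carbocycle closes. The fallback sets out from 16 and comes back at 20. Compound 16 is heated with methanol in toluene at 110 °C; retro-[4+2] loss of acetone gives an acyl ketene that methanol traps as methyl (9R,19S)-9-(tert-butyldimethylsilyloxy)-19-methoxy-3,5,7-trioxoicosanoate F1. This open-chain triketo ester is aromatized with Cs2CO3 in MeOH at rt, with AcOH added to finish the dehydration, which should give methyl 2-[(2R,12S)-2-(tert-butyldimethylsilyloxy)-12-methoxytridecyl]-4,6-dihydroxybenzoate F2. Treatment of F2 with Bu4NF in THF removes the silyl group, and the C3 alkoxide closes on the methyl ester to give 20.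

Step 9. Proton transfer from the α-position of the Weinreb amide to the dianion, followed by β-elimination of the silyloxy group, or sluggish acylation, may erode the coupling. The fallback sets out from 11 and comes back at 16. Compound 11 is reduced with iBu2AlH in THF at −78 °C to (3R,13S)-3-(tert-butyldimethylsilyloxy)-13-methoxytetradecanal F3. Aldol addition of dianion 15 (from 14 and LiN(iPr)2, THF, −78 °C) to this much more electrophilic partner should give 6-[(6R,16S)-6-(tert-butyldimethylsilyloxy)-4-hydroxy-16-methoxy-2-oxoheptadecyl]-2,2-dimethyl-4H-1,3-dioxin-4-one F4 as a mixture of carbinol epimers. Oxidation with Dess–Martin periodinane (CH2Cl2, NaHCO3, 0 °C) then converts both epimers into 16.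

Step 11. Desilylation may proceed while lactonization stalls, because the C7 phenoxide formed under the basic conditions lowers the electrophilicity of the dioxinone carbonyl. The fallback sets out from 18 and comes back at 20. The silyl ether is removed without base by HF·pyridine in THF, so that 19 is isolated. The dioxinone is then opened by hydroxide (LiOH, THF/H2O, 40 °C) to the carboxylate of 2,4-dihydroxy-6-[(2R,12S)-2-hydroxy-12-methoxytridecyl]benzoic acid F5. Acidification with dilute HCl at rt, without heating so that the resorcylic acid does not decarboxylate, should let this δ-hydroxy acid close to 20 by acyl–oxygen bond formation, with retention at C3.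

**Further compounds**

F1 | step 10 | methyl (9R,19S)-9-(tert-butyldimethylsilyloxy)-19-methoxy-3,5,7-trioxoicosanoate | CO[C@@H](C)CCCCCCCCC[C@@H](O[Si](C)(C)C(C)(C)C)CC(=O)CC(=O)CC(=O)CC(=O)OC
F2 | step 10 | methyl 2-[(2R,12S)-2-(tert-butyldimethylsilyloxy)-12-methoxytridecyl]-4,6-dihydroxybenzoate | CO[C@@H](C)CCCCCCCCC[C@@H](O[Si](C)(C)C(C)(C)C)Cc1cc(O)cc(O)c1C(=O)OC
F3 | step 9 | (3R,13S)-3-(tert-butyldimethylsilyloxy)-13-methoxytetradecanal | CO[C@@H](C)CCCCCCCCC[C@@H](O[Si](C)(C)C(C)(C)C)CC=O
F4 | step 9 | 6-[(6R,16S)-6-(tert-butyldimethylsilyloxy)-4-hydroxy-16-methoxy-2-oxoheptadecyl]-2,2-dimethyl-4H-1,3-dioxin-4-one | CO[C@@H](C)CCCCCCCCC[C@@H](O[Si](C)(C)C(C)(C)C)CC(O)CC(=O)CC1=CC(=O)OC(C)(C)O1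
F5 | step 11 | 2,4-dihydroxy-6-[(2R,12S)-2-hydroxy-12-methoxytridecyl]benzoic acid | CO[C@@H](C)CCCCCCCCC[C@@H](O)Cc1cc(O)cc(O)c1C(=O)O
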